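However large the transfer coefficient, c(J) in this flask cannot pass 56 mM, the level at which the step from X stops delivering.

    J + D.J → J.D.J (k1 = 0.346 /M/s)
    D + J → D.J (k2 = 0.565 /M/s)
    X ⇌ J, rate k3*(csat - [J]) (k3 = 2.43 /s, csat = 56 mM)
    D.J ⇌ L (K4 = 0.688, k4 = 0.0113 /s)
    J → Z (k5 = 0.0498 /s)
    G ⇌ D.J, rate k6*(cs6 - [D.J]) while solid is left; crystals form when [D.J] > cs6 (cs6 = 0.12 M, k6 = 0.820 /s)

D 1.5 M; X 56 mM (held); time 30 s

- elm: doubling the solubility in step 6, all else as stated
- birch: doubling the transfer coefficient of step 3, all else as stated
- maple: doubling the dissolution coefficient of step 6, all else as stated
- larch: doubling the saturation concentration of X, all else as stated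

- amounts and yields of D.J count G too
- given per volume of solution although it is solid: G
- at the start none of J is dissolved
- run time (flask): 30 s

* the D.J and G together standing at 30 s, as a percentage of the D charged
* the change that raises the amount of D.J and G together at 30 s, in percent of the D charged most ("none" if none brings more than 2 percentage points) (elm / birch / maple / larch / none)
* amount of D.J and G together at 30 s, in percent of the D charged, after larch

I turned the question round: what would have to be true for birch to rival larch? The transfer from X would have to be the slow side of the balance of J. At the charged amounts, transfer takes 0.412 s, while loss of J to D and to Z takes 1.11 s. Transfer is the faster, so c(J) should stand at 73.0% of saturation, or 0.0409 M. Birch lifts that share to 84.4%, whereas larch doubles the concentration itself.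

With c(J) steady, D falls pseudo-first-order. I carried its supply half-life, ln(2) over the rate constant of D + J times that c(J): 30.0 s. Over 30 s this uses 50.0% of D. Holding c(D.J) at its solubility, I charged 6.11% to J.D.J and L, which leaves 43.9%. Larch gives a half-life of 15.0 s, half of this one, and so 75.0% used. After a leak of 9.50%, 65.5% stands. Birch gives 26.0 s and 55.1% used. Elm and maple leave that half-life as it was, and with c(D.J) held at the doubled solubility, elm raises my charge to J.D.J and L to 12.2%, so I chose larch.

The forecast gave 45.2%, larch and 66.3%, on the ground that “Larch doubles the J supply, so it wins”. Mine stood lower, with the same choice.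

The simulation gave 45.3%, larch with 21 percentage points, and 66.3% after larch. At 3.00 s, c(J) stood at 73.4% of saturation. The half-life of 30.0 s leaves 50.0% of D at 30 s, and the flask held 48.2%.

For the neighbour flask read at 50 s, the same half-life leaves 31.5% of D. The computed neighbour holds 28.1%.

All constants were chosen freely; no experiment stands behind them.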